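**Plan**
1. Ring A is the 4,4-dimethylcyclohexadienone ring, numbered here as follows: carbon 1 is the ring C=O, carbon 2 bears the acetyl group, carbon 3 an OH, carbon 4 the two methyl groups, carbon 5 an OH and carbon 6 the CH2 bridge. Ring B is the benzene ring and ring C the pyran ring.
2. The retrosynthesis first cuts the bond between carbon 6 of ring A and the bridge CH2 (retro-Michael to an ortho-quinone methide of the chromene, bridge carbon from formaldehyde). It then cuts the 2–3 and 5–6 bonds of ring A together, and last the O–C and C–C bonds of ring C (to 2,4,6-trihydroxyacetophenone and prenal).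
3. Enabling feature: carbons 3, 4 and 5 of ring A form a dimethylmalonyl unit whose central carbon carries no hydrogen, and carbons 2 and 6 are the two α-carbons of the ring ketone. With the acetyl group on carbon 2 and a temporary tert-butyl ester on carbon 6, both are 1,3-dicarbonyl carbons, so an open-chain 3,5-dioxohexanoate and dimethylmalonyl dichloride should give ring A in one double C-acylation.
4. Forward: ring A is built first from acyclic pieces (steps 1–3, ester removed in step 3). Ring C is then fused to ring B (step 4), and the two halves are joined last through the methylene bridge (steps 5–6).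
5. Stereochemistry: the target has no stereocentre and no stereogenic double bond; only regiochemistry has to be controlled.

Key step: step 2

Remark: the enolised β-triketone and acylphloroglucinol units are written in the tautomeric form of the target SMILES; other tautomers are the same compounds.

Step 1
Reactants: 1 tert-butyl 3-oxobutanoate; 2 N-methoxy-N-methylacetamide
Product: 3 tert-butyl 3,5-dioxohexanoate
Conditions: LiN(iPr)2 (2.1 equiv, commercial solution), THF, −78 → 0 °C; 2 (1.0 equiv), −78 → 0 °C; cold aq. HCl
Reagents that add atoms: none
Why: Claisen-type acylation of the γ-carbon of the acetoacetate dienolate by an N-methoxy-N-methylamide is a standard route to 3,5-dioxo esters, because the chelated tetrahedral adduct collapses only on work-up and so prevents double addition and proton quench of the dienolate; no stereocentre is formed.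

Step 2
Reactants: 3 tert-butyl 3,5-dioxohexanoate; 4 2,2-dimethylpropanedioyl dichloride (dimethylmalonyl dichloride)
Product: 6 tert-butyl 5-acetyl-2,4-dihydroxy-3,3-dimethyl-6-oxocyclohexa-1,4-diene-1-carboxylate, via acyl chloride 5 (not isolated)
Conditions: MgCl2 (2.2 equiv), Et3N (4.5 equiv), MeCN, 0 °C; 4 (1.0 equiv) in CH2Cl2 added over 4 h (final 0.03 M), 0 °C → rt; DMAP (10 mol %), 40 °C; cold aq. citric acid
Reagents that add atoms: none
Why: Proposed new method: MgCl2/Et3N should turn 3 into a magnesium-chelated enolate whose diketone carbon (carbon 4 of the hexanoate chain) is C-acylated by one acyl chloride group of 4 to give 5, and the β-keto ester carbon (carbon 2 of the chain) of 5, enolised in the same way, should then attack the second acyl chloride group, so that the 2–3 and 5–6 bonds of ring A arise in one flask and the product leaves the equilibrium as its doubly enolised chelate. The closest known reaction types are the MgCl2/amine C-acylation of 1,3-dicarbonyl compounds with acyl chlorides and the cyclo-diacylation of 3-oxoglutarate diesters or ketone enol ethers with malonyl dichlorides to cyclohexane-1,3,5-triones (Effenberger cyclisation). Ring A closes by attack of the enolate carbon on the acyl chloride in a 6-(enolendo)-exo-trig mode, which is allowed and is helped by the gem-dimethyl group of 4. No stereocentre is formed. The step needs C- over O-acylation, reaction at chain carbons 2 and 4 but not at the terminal methyl group, and ring closure over chain growth: the temporary tert-butyl ester makes chain carbon 2 a 1,3-dicarbonyl carbon like chain carbon 4 while the terminal methyl group stays non-enolised under amine base, magnesium chelation ties up the enolate oxygens, DMAP re-opens any enol lactone to an acylpyridinium ion that can still close on carbon, 4 has no α-hydrogen and so cannot form a ketene, and slow addition at high dilution favours the ring.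

Step 3
Reactants: 6 tert-butyl 5-acetyl-2,4-dihydroxy-3,3-dimethyl-6-oxocyclohexa-1,4-diene-1-carboxylate
Product: 8 acetylfilicinic acid (2-acetyl-3,5-dihydroxy-4,4-dimethylcyclohexa-2,5-dien-1-one), via carboxylic acid 7 (not isolated)
Conditions: CF3CO2H/CH2Cl2 (1:4), rt; evaporation; toluene, 80 °C
Reagents that add atoms: none
Why: Acidolysis of the tert-butyl ester (loss of isobutene) should give a β-keto acid that decarboxylates through a six-membered hydrogen-bonded transition state on gentle heating, which removes the activating group and frees carbon 6 of ring A, while the β-triketone and the acetyl group are inert to CF3CO2H.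

Step 4
Reactants: 9 1-(2,4,6-trihydroxyphenyl)ethan-1-one; 10 3-methylbut-2-enal
Product: 12 1-(5,7-dihydroxy-2,2-dimethyl-2H-chromen-8-yl)ethan-1-one, via dienone 11 (not isolated)
Conditions: 10 (1.1 equiv), pyridine, 110 °C, sealed tube; chromatography
Reagents that add atoms: none
Why: Aldol-type C-alkylation of the phloroglucinol ring by the enal, dehydration to dienone 11 and oxa-6π electrocyclisation (the standard enal chromenylation of acylphloroglucinols) should build ring C, closure on the oxygen ortho to the acetyl group giving the 8-acetyl isomer 12; the 6-acetyl isomer from closure on the para oxygen is expected as a by-product and is removed by chromatography, and no stereocentre is formed.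

Step 5
Reactants: 12 1-(5,7-dihydroxy-2,2-dimethyl-2H-chromen-8-yl)ethan-1-one
Product: 13 1-{6-[(dimethylamino)methyl]-5,7-dihydroxy-2,2-dimethyl-2H-chromen-8-yl}ethan-1-one
Conditions: CH2O (37% aq., 1.05 equiv), Me2NH (40% aq., 1.1 equiv), EtOH, 0 °C → rt
Reagents that add atoms: formaldehyde, C=O; dimethylamine, CNC
Why: A phenolic Mannich reaction should take place at the only unsubstituted carbon of ring B (carbon 6 of the chromene, activated by two ortho hydroxy groups) with the iminium ion formed from formaldehyde and dimethylamine, the acetyl methyl group and the chromene double bond being far less nucleophilic.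

Step 6
Reactants: 13 1-{6-[(dimethylamino)methyl]-5,7-dihydroxy-2,2-dimethyl-2H-chromen-8-yl}ethan-1-one; 8 acetylfilicinic acid
Product: 15 2-acetyl-6-[(8-acetyl-5,7-dihydroxy-2,2-dimethyl-2H-chromen-6-yl)methyl]-3,5-dihydroxy-4,4-dimethylcyclohexa-2,5-dien-1-one, via quinone methide 14 (not isolated)
Conditions: 8 (1.0 equiv), 13 (1.05 equiv), degassed 1,4-dioxane, 90 °C, slow nitrogen stream
Reagents that add atoms: none
Why: Proton transfer from the strongly acidic triketone 8 to the amine of 13 should trigger loss of dimethylamine to ortho-quinone methide 14, to which the enolate of 8 adds through its only free ring carbon (carbon 6 of ring A) in a Michael addition that restores aromatic ring B (the known alkylation of 1,3-dicarbonyl compounds by phenolic Mannich bases); no stereocentre is formed.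

**Compound list**
1 | tert-butyl 3-oxobutanoate (tert-butyl acetoacetate) | CC(=O)CC(=O)OC(C)(C)C | starting material
2 | N-methoxy-N-methylacetamide | CC(=O)N(C)OC | starting material
3 | tert-butyl 3,5-dioxohexanoate | CC(=O)CC(=O)CC(=O)OC(C)(C)C | intermediate
4 | 2,2-dimethylpropanedioyl dichloride (dimethylmalonyl dichloride) | CC(C)(C(Cl)=O)C(Cl)=O | starting material
5 | tert-butyl 4-acetyl-7-chloro-6,6-dimethyl-3,5,7-trioxoheptanoate | CC(=O)C(C(=O)CC(=O)OC(C)(C)C)C(=O)C(C)(C)C(Cl)=O | intermediate
6 | tert-butyl 5-acetyl-2,4-dihydroxy-3,3-dimethyl-6-oxocyclohexa-1,4-diene-1-carboxylate | CC(=O)C1=C(O)C(C)(C)C(O)=C(C(=O)OC(C)(C)C)C1=O | intermediate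
7 | 5-acetyl-2,4-dihydroxy-3,3-dimethyl-6-oxocyclohexa-1,4-diene-1-carboxylic acid | CC(=O)C1=C(O)C(C)(C)C(O)=C(C(=O)O)C1=O | intermediate
8 | acetylfilicinic acid (2-acetyl-3,5-dihydroxy-4,4-dimethylcyclohexa-2,5-dien-1-one) | CC(=O)C1=C(O)C(C)(C)C(O)=CC1=O | intermediate
9 | 1-(2,4,6-trihydroxyphenyl)ethan-1-one | CC(=O)c1c(O)cc(O)cc1O | starting material
10 | 3-methylbut-2-enal | CC(C)=CC=O | starting material
11 | (6Z)-2-acetyl-3,5-dihydroxy-6-(3-methylbut-2-en-1-ylidene)cyclohexa-2,4-dien-1-one | CC(=O)C1=C(O)C=C(O)/C(=C/C=C(C)C)C1=O | intermediate
12 | 1-(5,7-dihydroxy-2,2-dimethyl-2H-chromen-8-yl)ethan-1-one | CC(=O)c1c(O)cc(O)c2C=CC(C)(C)Oc12 | intermediate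
13 | 1-{6-[(dimethylamino)methyl]-5,7-dihydroxy-2,2-dimethyl-2H-chromen-8-yl}ethan-1-one | CC(=O)c1c(O)c(CN(C)C)c(O)c2C=CC(C)(C)Oc12 | intermediate
14 | 8-acetyl-7-hydroxy-2,2-dimethyl-6-methylidene-2H-chromen-5(6H)-one | CC(=O)C1=C(O)C(=C)C(=O)C2=C1OC(C)(C)C=C2 | intermediate
15 | 2-acetyl-6-[(8-acetyl-5,7-dihydroxy-2,2-dimethyl-2H-chromen-6-yl)methyl]-3,5-dihydroxy-4,4-dimethylcyclohexa-2,5-dien-1-one | CC(=O)C1=C(O)C(C)(C)C(O)=C(Cc2c(O)c3c(c(C(C)=O)c2O)OC(C)(C)C=C3)C1=O | target

Total step count: 6. Longest linear sequence: 4 steps (steps 1, 2, 3 and 6); the chromene branch (steps 4 and 5) joins in step 6.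

**Steps most likely to fail**

Step 2. After the first C–C bond, the chelated enolate may close through oxygen to an enol lactone that does not return, or the second acyl chloride group may react between molecules and give oligomers. The fallback uses known chemistry; it sets out from 9 and returns to the route at 8. Compound 9 is C-methylated with MeI and NaOMe in MeOH at 0 °C → rt, first to 1-(2,4,6-trihydroxy-3-methylphenyl)ethan-1-one F1, which is not isolated. A second methylation on the same ring carbon then dearomatises the ring and gives acetylfilicinic acid 8. This is the classical geminal C-methylation of acylphloroglucinols, and steps 1–3 are then not needed.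

Step 6. The aminomethyl or methylene unit may be exchanged between the partners by retro-Mannich and retro-Michael equilibria, which would give symmetric methylene-bridged dimers, or the Mannich base may ionise too slowly. The fallback reverses the roles of the two halves; it sets out from 8 and returns at 15. Compound 8 is aminomethylated at carbon 6 of ring A with aqueous CH2O and Me2NH in EtOH to give 2-acetyl-6-[(dimethylamino)methyl]-3,5-dihydroxy-4,4-dimethylcyclohexa-2,5-dien-1-one F2. In MeCN at rt → 50 °C, the Mannich base should lose dimethylamine to 2-acetyl-3-hydroxy-4,4-dimethyl-6-methylidenecyclohex-2-ene-1,5-dione F3, which is not isolated. Chromene 12 then adds to this acceptor through its only free aromatic carbon (carbon 6 of the chromene) in a Friedel–Crafts-type Michael addition, a pattern known from couplings of phloroglucinols with alkylidene β-triketones, and gives 15.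

Step 4. The ring may close on the oxygen para to the acetyl group, giving the wrong regioisomer, and a second chromene ring may be added. The fallback sets out from 9 and returns at 12. The most acidic, non-chelated 4-hydroxy group of 9 is tosylated selectively (TsCl 1.0 equiv, K2CO3, acetone, rt) to 4-acetyl-3,5-dihydroxyphenyl 4-methylbenzenesulfonate F4. Chromenylation with 10 (pyridine, 110 °C) can then close only on an oxygen ortho to the acetyl group and should give 8-acetyl-7-hydroxy-2,2-dimethyl-2H-chromen-5-yl 4-methylbenzenesulfonate F5. Cleavage of the sulfonate (KOH, aq. MeOH, 60 °C) gives 12 as a single regioisomer.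

**Further compounds**
F1 | step 2 | 1-(2,4,6-trihydroxy-3-methylphenyl)ethan-1-one | CC(=O)c1c(O)cc(O)c(C)c1O
F2 | step 6 | 2-acetyl-6-[(dimethylamino)methyl]-3,5-dihydroxy-4,4-dimethylcyclohexa-2,5-dien-1-one | CC(=O)C1=C(O)C(C)(C)C(O)=C(CN(C)C)C1=O
F3 | step 6 | 2-acetyl-3-hydroxy-4,4-dimethyl-6-methylidenecyclohex-2-ene-1,5-dione | CC(=O)C1=C(O)C(C)(C)C(=O)C(=C)C1=O
F4 | step 4 | 4-acetyl-3,5-dihydroxyphenyl 4-methylbenzenesulfonate | CC(=O)c1c(O)cc(OS(=O)(=O)c2ccc(C)cc2)cc1O
F5 | step 4 | 8-acetyl-7-hydroxy-2,2-dimethyl-2H-chromen-5-yl 4-methylbenzenesulfonate | CC(=O)c1c(O)cc(OS(=O)(=O)c3ccc(C)cc3)c2C=CC(C)(C)Oc12
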